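**Assumption:** the SMILES is taken literally as (2S,5R,9S,10R,13S): a trans-decalin with the C9 chain trans to the C10 methyl and the C2 ester axial, cis to the C10 methyl (labdane numbering). The catalyst and ligand enantiomers in steps 1 and 14 are assigned by the usual models and must be confirmed on first use.

## Retrosynthetic overview

1. The C13 centre and acid come from copper-catalysed asymmetric conjugate methylation of an E-enoate, itself grown from a C9 allyl group (hydroboration, oxidation, Wittig).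
2. The axial C2 isovalerate comes from reduction of a C2 ketone from the open β face, then acylation.
3. The axial C9 chain and the C8 methylene come from Tsuji decarboxylative allylation of a bicyclic allyl β-keto ester (attack anti to the C10 methyl), then non-basic methylenation.
4. Ring A comes from ketoisophorone; ring B is closed onto it by SnCl4 cation–olefin cyclization, in which a temporary equatorial C2 silyloxy centre relays chirality to C5 and C10.
5. The cyclization precursor comes from the ring A enol triflate (Negishi coupling, crossed Claisen), and the triflate from Noyori transfer hydrogenation of ketoisophorone.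

## Route

Step 1
Reactants: 1 ketoisophorone (2,6,6-trimethylcyclohex-2-ene-1,4-dione)
Product: 2 (R)-4-hydroxy-2,6,6-trimethylcyclohex-2-en-1-one
Conditions: RuCl[(R,R)-TsDPEN](p-cymene) (0.5 mol%), HCO2H/Et3N 5:2, CH2Cl2, 25 °C
Reagents that add atoms: none
Why: Noyori asymmetric transfer hydrogenation reduces only the less hindered C4 carbonyl (the C1 carbonyl is flanked by the gem-dimethyl and the vinylic methyl); with the alkenyl group in the aryl role of the Noyori model the (R,R) catalyst gives the (R)-carbinol, the relay stereocentre.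

Step 2
Reactants: 2 (R)-4-hydroxy-2,6,6-trimethylcyclohex-2-en-1-one; 3 tert-butyldimethylsilyl chloride
Product: 4 (R)-4-[(tert-butyldimethylsilyl)oxy]-2,6,6-trimethylcyclohex-2-en-1-one
Conditions: TBSCl, imidazole, DMF, 25 °C
Reagents that add atoms: tert-butyldimethylsilyl chloride (3), CC(C)(C)[Si](C)(C)Cl
Why: Imidazole-promoted silylation masks the hydroxyl for the hydride, organozinc and enolate steps without touching the stereocentre.

Step 3
Reactants: 4 (R)-4-[(tert-butyldimethylsilyl)oxy]-2,6,6-trimethylcyclohex-2-en-1-one; 5 N-phenylbis(trifluoromethanesulfonimide)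
Product: 7 (S)-4-[(tert-butyldimethylsilyl)oxy]-2,6,6-trimethylcyclohex-1-en-1-yl trifluoromethanesulfonate, via lithium enolate 6 (not isolated)
Conditions: LiBH(s-Bu)3, THF, −78 °C; then PhNTf2, −78 → 25 °C
Reagents that add atoms: N-phenylbis(trifluoromethanesulfonimide) (5), O=S(=O)(N(c1ccccc1)S(=O)(=O)C(F)(F)F)C(F)(F)F
Why: Conjugate hydride reduction (1,2-attack is blocked by the α-methyl and the gem-dimethyl) gives one regiodefined enolate that is O-triflated in the same flask; the carbinol is untouched and its descriptor changes from R to S only through CIP priorities.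

Step 4
Reactants: 7 (S)-4-[(tert-butyldimethylsilyl)oxy]-2,6,6-trimethylcyclohex-1-en-1-yl trifluoromethanesulfonate; 8 (3-ethoxy-3-oxopropyl)zinc bromide
Product: 9 ethyl 3-[(S)-4-[(tert-butyldimethylsilyl)oxy]-2,6,6-trimethylcyclohex-1-en-1-yl]propanoate
Conditions: PdCl2(dppf) (5 mol%), THF/NMP, 60 °C
Reagents that add atoms: (3-ethoxy-3-oxopropyl)zinc bromide (8), CCOC(=O)CC[Zn]Br
Why: Negishi sp2–sp3 cross-coupling of the enol triflate with the ester-stabilised zinc homoenolate; the bidentate dppf ligand favours reductive elimination over β-hydride elimination.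

Step 5
Reactants: 9 ethyl 3-[(S)-4-[(tert-butyldimethylsilyl)oxy]-2,6,6-trimethylcyclohex-1-en-1-yl]propanoate; 10 allyl acetate
Product: 11 allyl 5-[(S)-4-[(tert-butyldimethylsilyl)oxy]-2,6,6-trimethylcyclohex-1-en-1-yl]-3-oxopentanoate
Conditions: LDA (3.1 equiv), allyl acetate (3 equiv), THF, −78 °C; then 9, −78 → 0 °C
Reagents that add atoms: allyl acetate (10), CC(=O)OCC=C
Why: Crossed Claisen condensation: the preformed lithium enolate of allyl acetate, used in excess, acylates on the unhindered ethyl ester and the product is protected as its enolate until work-up.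

Step 6
Reactants: 11 allyl 5-[(S)-4-[(tert-butyldimethylsilyl)oxy]-2,6,6-trimethylcyclohex-1-en-1-yl]-3-oxopentanoate
Product: 13 allyl (1S,4aR,7R,8aR)-7-hydroxy-5,5,8a-trimethyl-2-oxodecahydronaphthalene-1-carboxylate, via silyl ether 12 (not isolated)
Conditions: SnCl4 (2 equiv), wet CH2Cl2, 0 → 25 °C; aqueous quench, then crude in MeCN, 48% aq HF, 25 °C
Reagents that add atoms: none
Why: Lewis acid-promoted cation–olefin cyclization terminated by the β-keto ester enol closes ring B through a chair–chair transition state to the trans-decalin; with the C2 silyloxy group equatorial, H5 enters cis and the C10 methyl trans to it, so the (S)-carbinol dictates 5R,10R, the C9 ester settles equatorial, and HF then removes the silyl group.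

Step 7
Reactants: 13 allyl (1S,4aR,7R,8aR)-7-hydroxy-5,5,8a-trimethyl-2-oxodecahydronaphthalene-1-carboxylate
Product: 14 (1R,4aR,7R,8aR)-1-allyl-7-hydroxy-5,5,8a-trimethyloctahydronaphthalen-2(1H)-one
Conditions: Pd(PPh3)4 (5 mol%), THF, 25 °C
Reagents that add atoms: none
Why: Tsuji decarboxylative allylation: zerovalent palladium ionises the allyl ester, loss of CO2 gives the enolate only at C9, and C-allylation occurs on the axial face anti to the adjacent axial C10 methyl, giving the kinetic axial allyl (chain trans to the C10 methyl) under neutral conditions that do not epimerise it.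

Step 8
Reactants: 14 (1R,4aR,7R,8aR)-1-allyl-7-hydroxy-5,5,8a-trimethyloctahydronaphthalen-2(1H)-one; 15 dibromomethane
Product: 16 (2R,4aR,8S,8aR)-8-allyl-4,4,8a-trimethyl-7-methylenedecahydronaphthalen-2-ol
Conditions: Zn, CH2Br2, TiCl4 (excess), THF/CH2Cl2, 0 → 25 °C
Reagents that add atoms: dibromomethane (15), BrCBr
Why: Takai–Lombardo methylenation with the non-basic zinc–titanium methylene reagent converts the hindered, enolisable ketone into the exocyclic alkene without epimerising C9, which is thereby fixed; the free hydroxyl only consumes extra reagent.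

Step 9
Reactants: 16 (2R,4aR,8S,8aR)-8-allyl-4,4,8a-trimethyl-7-methylenedecahydronaphthalen-2-ol
Product: 17 (4aR,8S,8aR)-8-allyl-4,4,8a-trimethyl-7-methyleneoctahydronaphthalen-2(1H)-one
Conditions: Dess–Martin periodinane, NaHCO3, CH2Cl2, 25 °C
Reagents that add atoms: none
Why: Dess–Martin oxidation turns the equatorial relay alcohol into the C2 ketone, erasing the temporary stereocentre after it has set C5 and C10.

Step 10
Reactants: 17 (4aR,8S,8aR)-8-allyl-4,4,8a-trimethyl-7-methyleneoctahydronaphthalen-2(1H)-one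
Product: 18 (2S,4aR,8S,8aR)-8-allyl-4,4,8a-trimethyl-7-methylenedecahydronaphthalen-2-ol
Conditions: LiBH(s-Bu)3, THF, −78 °C
Reagents that add atoms: none
Why: Bulky hydride reduction: the α face of the C2 carbonyl is shielded by the two syn-axial methyls (on C10 and C4), so hydride enters equatorially from the β face and gives the axial 2S alcohol.

Step 11
Reactants: 18 (2S,4aR,8S,8aR)-8-allyl-4,4,8a-trimethyl-7-methylenedecahydronaphthalen-2-ol; 19 3-methylbutanoyl chloride (isovaleryl chloride)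
Product: 20 (2S,4aR,8S,8aR)-8-allyl-4,4,8a-trimethyl-7-methylenedecahydronaphthalen-2-yl 3-methylbutanoate
Conditions: isovaleryl chloride (3 equiv), DMAP, Et3N, CH2Cl2, 40 °C
Reagents that add atoms: 3-methylbutanoyl chloride (19), CC(C)CC(=O)Cl
Why: DMAP-catalysed acylation through the acylpyridinium ion esterifies the hindered axial alcohol with retention; excess reagent and warming compensate for the 1,3-diaxial methyls.

Step 12
Reactants: 20 (2S,4aR,8S,8aR)-8-allyl-4,4,8a-trimethyl-7-methylenedecahydronaphthalen-2-yl 3-methylbutanoate; 21 hydrogen peroxide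
Product: 23 (2S,4aR,8S,8aR)-8-(3-hydroxypropyl)-4,4,8a-trimethyl-7-methylenedecahydronaphthalen-2-yl 3-methylbutanoate, via alkylborane 22 (not isolated)
Conditions: Sia2BH (from BH3·THF and 2-methylbut-2-ene), THF, 0 °C; then 30% H2O2, aq NaOAc, 0 → 25 °C
Reagents that add atoms: hydrogen peroxide (21), OO
Why: Anti-Markovnikov hydroboration–oxidation: the bulky dialkylborane reacts with the monosubstituted terminal alkene much faster than with the hindered 1,1-disubstituted exocyclic alkene and does not reduce the ester, and buffered peroxide spares the isovalerate.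

Step 13
Reactants: 23 (2S,4aR,8S,8aR)-8-(3-hydroxypropyl)-4,4,8a-trimethyl-7-methylenedecahydronaphthalen-2-yl 3-methylbutanoate; 24 methyl (triphenylphosphoranylidene)acetate
Product: 26 methyl (E)-5-[(1S,4aR,7S,8aR)-5,5,8a-trimethyl-2-methylene-7-(3-methylbutanoyloxy)decahydronaphthalen-1-yl]pent-2-enoate, via aldehyde 25 (not isolated)
Conditions: Dess–Martin periodinane, NaHCO3, CH2Cl2, 25 °C; then 24, 25 °C
Reagents that add atoms: methyl (triphenylphosphoranylidene)acetate (24), COC(=O)C=P(c1ccccc1)(c1ccccc1)c1ccccc1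
Why: Dess–Martin oxidation to the aldehyde followed in the same flask by Wittig olefination with the stabilised ylide gives the E-enoate; no stereocentre is α to the aldehyde.

Step 14
Reactants: 26 methyl (E)-5-[(1S,4aR,7S,8aR)-5,5,8a-trimethyl-2-methylene-7-(3-methylbutanoyloxy)decahydronaphthalen-1-yl]pent-2-enoate; 27 methylmagnesium bromide
Product: 28 methyl (S)-3-methyl-5-[(1S,4aR,7S,8aR)-5,5,8a-trimethyl-2-methylene-7-(3-methylbutanoyloxy)decahydronaphthalen-1-yl]pentanoate
Conditions: CuI (copper iodide, 2 mol%), (S)-Tol-BINAP (3 mol%), MeMgBr (4 equiv), t-BuOMe, −20 °C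
Reagents that add atoms: methylmagnesium bromide (27), C[Mg]Br
Why: Copper-catalysed asymmetric conjugate addition of the Grignard reagent to the E-enoate; the Tol-BINAP–copper complex controls the face (reagent control, remote from the decalin) and sets 13S, while the hindered isovalerate is not attacked at −20 °C.

Step 15
Reactants: 28 methyl (S)-3-methyl-5-[(1S,4aR,7S,8aR)-5,5,8a-trimethyl-2-methylene-7-(3-methylbutanoyloxy)decahydronaphthalen-1-yl]pentanoate; 29 lithium hydroxide
Product: 30 (S)-3-methyl-5-[(1S,4aR,7S,8aR)-5,5,8a-trimethyl-2-methylene-7-(3-methylbutanoyloxy)decahydronaphthalen-1-yl]pentanoic acid (CNP0168901.1)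
Conditions: LiOH·H2O (2 equiv), THF/MeOH/H2O, 0 → 25 °C; then cold 1 M HCl to pH 3
Reagents that add atoms: lithium hydroxide (29), [Li+].[OH-]
Why: Saponification of the unhindered methyl ester; the axial isovalerate, shielded by two syn-axial methyls, hydrolyses far more slowly, and C13 (β to the carboxyl) cannot epimerise.

## Compound list

1 | ketoisophorone (2,6,6-trimethylcyclohex-2-ene-1,4-dione) | CC1=CC(=O)CC(C)(C)C1=O | starting material
2 | (R)-4-hydroxy-2,6,6-trimethylcyclohex-2-en-1-one | CC1=C[C@H](O)CC(C)(C)C1=O | intermediate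
3 | tert-butyldimethylsilyl chloride | CC(C)(C)[Si](C)(C)Cl | starting material
4 | (R)-4-[(tert-butyldimethylsilyl)oxy]-2,6,6-trimethylcyclohex-2-en-1-one | CC1=C[C@H](O[Si](C)(C)C(C)(C)C)CC(C)(C)C1=O | intermediate
5 | N-phenylbis(trifluoromethanesulfonimide) | O=S(=O)(N(c1ccccc1)S(=O)(=O)C(F)(F)F)C(F)(F)F | starting material
6 | lithium (S)-4-[(tert-butyldimethylsilyl)oxy]-2,6,6-trimethylcyclohex-1-en-1-olate (not isolated) | CC1=C([O-])C(C)(C)C[C@@H](O[Si](C)(C)C(C)(C)C)C1.[Li+] | intermediate
7 | (S)-4-[(tert-butyldimethylsilyl)oxy]-2,6,6-trimethylcyclohex-1-en-1-yl trifluoromethanesulfonate | CC1=C(OS(=O)(=O)C(F)(F)F)C(C)(C)C[C@@H](O[Si](C)(C)C(C)(C)C)C1 | intermediate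
8 | (3-ethoxy-3-oxopropyl)zinc bromide | CCOC(=O)CC[Zn]Br | starting material
9 | ethyl 3-[(S)-4-[(tert-butyldimethylsilyl)oxy]-2,6,6-trimethylcyclohex-1-en-1-yl]propanoate | CC1=C(CCC(=O)OCC)C(C)(C)C[C@@H](O[Si](C)(C)C(C)(C)C)C1 | intermediate
10 | allyl acetate | CC(=O)OCC=C | starting material
11 | allyl 5-[(S)-4-[(tert-butyldimethylsilyl)oxy]-2,6,6-trimethylcyclohex-1-en-1-yl]-3-oxopentanoate | CC1=C(CCC(=O)CC(=O)OCC=C)C(C)(C)C[C@@H](O[Si](C)(C)C(C)(C)C)C1 | intermediate
12 | allyl (1S,4aR,7R,8aR)-7-[(tert-butyldimethylsilyl)oxy]-5,5,8a-trimethyl-2-oxodecahydronaphthalene-1-carboxylate (not isolated) | O=C1CC[C@@H]2C(C)(C)C[C@@H](O[Si](C)(C)C(C)(C)C)C[C@@]2(C)[C@@H]1C(=O)OCC=C | intermediate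
13 | allyl (1S,4aR,7R,8aR)-7-hydroxy-5,5,8a-trimethyl-2-oxodecahydronaphthalene-1-carboxylate | O=C1CC[C@@H]2C(C)(C)C[C@@H](O)C[C@@]2(C)[C@@H]1C(=O)OCC=C | intermediate
14 | (1R,4aR,7R,8aR)-1-allyl-7-hydroxy-5,5,8a-trimethyloctahydronaphthalen-2(1H)-one | O=C1CC[C@@H]2C(C)(C)C[C@@H](O)C[C@@]2(C)[C@H]1CC=C | intermediate
15 | dibromomethane | BrCBr | starting material
16 | (2R,4aR,8S,8aR)-8-allyl-4,4,8a-trimethyl-7-methylenedecahydronaphthalen-2-ol | C=C1CC[C@@H]2C(C)(C)C[C@@H](O)C[C@@]2(C)[C@H]1CC=C | intermediate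
17 | (4aR,8S,8aR)-8-allyl-4,4,8a-trimethyl-7-methyleneoctahydronaphthalen-2(1H)-one | C=C1CC[C@@H]2C(C)(C)CC(=O)C[C@@]2(C)[C@H]1CC=C | intermediate
18 | (2S,4aR,8S,8aR)-8-allyl-4,4,8a-trimethyl-7-methylenedecahydronaphthalen-2-ol | C=C1CC[C@@H]2C(C)(C)C[C@H](O)C[C@@]2(C)[C@H]1CC=C | intermediate
19 | 3-methylbutanoyl chloride (isovaleryl chloride) | CC(C)CC(=O)Cl | starting material
20 | (2S,4aR,8S,8aR)-8-allyl-4,4,8a-trimethyl-7-methylenedecahydronaphthalen-2-yl 3-methylbutanoate | C=C1CC[C@@H]2C(C)(C)C[C@H](OC(=O)CC(C)C)C[C@@]2(C)[C@H]1CC=C | intermediate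
21 | hydrogen peroxide | OO | starting material
22 | (2S,4aR,8S,8aR)-8-{3-[bis(3-methylbutan-2-yl)boranyl]propyl}-4,4,8a-trimethyl-7-methylenedecahydronaphthalen-2-yl 3-methylbutanoate (not isolated) | C=C1CC[C@@H]2C(C)(C)C[C@H](OC(=O)CC(C)C)C[C@@]2(C)[C@H]1CCCB(C(C)C(C)C)C(C)C(C)C | intermediate
23 | (2S,4aR,8S,8aR)-8-(3-hydroxypropyl)-4,4,8a-trimethyl-7-methylenedecahydronaphthalen-2-yl 3-methylbutanoate | C=C1CC[C@@H]2C(C)(C)C[C@H](OC(=O)CC(C)C)C[C@@]2(C)[C@H]1CCCO | intermediate
24 | methyl (triphenylphosphoranylidene)acetate | COC(=O)C=P(c1ccccc1)(c1ccccc1)c1ccccc1 | starting material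
25 | (2S,4aR,8S,8aR)-4,4,8a-trimethyl-7-methylene-8-(3-oxopropyl)decahydronaphthalen-2-yl 3-methylbutanoate (not isolated) | C=C1CC[C@@H]2C(C)(C)C[C@H](OC(=O)CC(C)C)C[C@@]2(C)[C@H]1CCC=O | intermediate
26 | methyl (E)-5-[(1S,4aR,7S,8aR)-5,5,8a-trimethyl-2-methylene-7-(3-methylbutanoyloxy)decahydronaphthalen-1-yl]pent-2-enoate | C=C1CC[C@@H]2C(C)(C)C[C@H](OC(=O)CC(C)C)C[C@@]2(C)[C@H]1CC/C=C/C(=O)OC | intermediate
27 | methylmagnesium bromide | C[Mg]Br | starting material
28 | methyl (S)-3-methyl-5-[(1S,4aR,7S,8aR)-5,5,8a-trimethyl-2-methylene-7-(3-methylbutanoyloxy)decahydronaphthalen-1-yl]pentanoate | C=C1CC[C@@H]2C(C)(C)C[C@H](OC(=O)CC(C)C)C[C@@]2(C)[C@H]1CC[C@H](C)CC(=O)OC | intermediate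
29 | lithium hydroxide | [Li+].[OH-] | starting material
30 | (S)-3-methyl-5-[(1S,4aR,7S,8aR)-5,5,8a-trimethyl-2-methylene-7-(3-methylbutanoyloxy)decahydronaphthalen-1-yl]pentanoic acid (CNP0168901.1) | C=C1CC[C@@H]2C(C)(C)C[C@H](OC(=O)CC(C)C)C[C@@]2(C)[C@H]1CC[C@H](C)CC(=O)O | target

## Step count and risks

Total steps: 15. Longest linear sequence: 15 (fully linear from ketoisophorone 1).

The three steps most likely to fail are 7, 4 and 14.

**Step 7 (decarboxylative allylation, contra-thermodynamic axial C9).** Risks are protonated ketone, diallylation, or the equatorial epimer. The fallback makes the same C9 enolate regiospecifically without palladium. It sets out from 13 and returns at 14.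
- Transesterification of 13 with benzyl alcohol (DMAP, toluene, 110 °C, allyl alcohol distilled off) gives benzyl (1S,4aR,7R,8aR)-7-hydroxy-5,5,8a-trimethyl-2-oxodecahydronaphthalene-1-carboxylate F3.
- Hydrogenolysis (H2, Pd/C, EtOAc, 0 °C) gives (1S,4aR,7R,8aR)-7-hydroxy-5,5,8a-trimethyl-2-oxodecahydronaphthalene-1-carboxylic acid F4.
- Silylation (TMSCl, Et3N) and heating in toluene at 100 °C moves silicon from the carboxyl to the ketone oxygen with loss of CO2, giving the regiodefined bis-silyl compound trimethyl{[(4aR,7R,8aR)-5,5,8a-trimethyl-7-(trimethylsilyloxy)-3,4,4a,5,6,7,8,8a-octahydronaphthalen-2-yl]oxy}silane F5.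
- MeLi (THF, 0 °C) releases the lithium enolate, which is alkylated with allyl bromide at −78 °C from the face anti to the C10 methyl; the C2 silyl ether falls off in the dilute acid work-up, giving 14.

**Step 4 (alkylzinc coupling to a tetrasubstituted, hindered enol triflate).** Risks are slow oxidative addition and reduced product. The fallback attaches the chain by a Heck reaction. It sets out from 7 and returns at 11, bypassing 9 and step 5.
- 7 and methyl vinyl ketone (Pd(OAc)2, PPh3, Et3N, DMF, 75 °C) give (S,E)-4-{4-[(tert-butyldimethylsilyl)oxy]-2,6,6-trimethylcyclohex-1-en-1-yl}but-3-en-2-one F1.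
- Conjugate reduction of the disubstituted enone double bond with [(Ph3P)CuH]6 (benzene, 25 °C) gives 4-{(S)-4-[(tert-butyldimethylsilyl)oxy]-2,6,6-trimethylcyclohex-1-en-1-yl}butan-2-one F2.
- C-acylation at the methyl group with diallyl carbonate and NaH (THF, 65 °C) gives 11.

**Step 14 (asymmetric conjugate methylation).** Risks are low conversion with MeMgBr, modest ee, or the wrong sense. The fallback sets C13 by asymmetric conjugate reduction instead. It sets out from 23 and returns at 28.
- 23 is oxidised (Dess–Martin periodinane) to aldehyde 25, this time isolated.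
- MeMgBr (THF, −78 °C) gives (2S,4aR,8S,8aR)-8-(3-hydroxybutyl)-4,4,8a-trimethyl-7-methylenedecahydronaphthalen-2-yl 3-methylbutanoate F6 (carbinol epimers).
- Dess–Martin oxidation gives (2S,4aR,8S,8aR)-4,4,8a-trimethyl-7-methylene-8-(3-oxobutyl)decahydronaphthalen-2-yl 3-methylbutanoate F7.
- Horner–Wadsworth–Emmons olefination (trimethyl phosphonoacetate, NaH, THF) gives methyl (E)-3-methyl-5-[(1S,4aR,7S,8aR)-5,5,8a-trimethyl-2-methylene-7-(3-methylbutanoyloxy)decahydronaphthalen-1-yl]pent-2-enoate F8; the Z isomer is removed by chromatography.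
- Copper hydride reduction (Cu(OAc)2, p-Tol-BINAP enantiomer chosen for 13S, polymethylhydrosiloxane, t-BuOH, toluene, 25 °C) gives 28 without touching the exocyclic alkene.

## Further compounds

F1 | step 4 | (S,E)-4-{4-[(tert-butyldimethylsilyl)oxy]-2,6,6-trimethylcyclohex-1-en-1-yl}but-3-en-2-one | CC1=C(/C=C/C(C)=O)C(C)(C)C[C@@H](O[Si](C)(C)C(C)(C)C)C1
F2 | step 4 | 4-{(S)-4-[(tert-butyldimethylsilyl)oxy]-2,6,6-trimethylcyclohex-1-en-1-yl}butan-2-one | CC1=C(CCC(C)=O)C(C)(C)C[C@@H](O[Si](C)(C)C(C)(C)C)C1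
F3 | step 7 | benzyl (1S,4aR,7R,8aR)-7-hydroxy-5,5,8a-trimethyl-2-oxodecahydronaphthalene-1-carboxylate | O=C1CC[C@@H]2C(C)(C)C[C@@H](O)C[C@@]2(C)[C@@H]1C(=O)OCc1ccccc1
F4 | step 7 | (1S,4aR,7R,8aR)-7-hydroxy-5,5,8a-trimethyl-2-oxodecahydronaphthalene-1-carboxylic acid | O=C1CC[C@@H]2C(C)(C)C[C@@H](O)C[C@@]2(C)[C@@H]1C(=O)O
F5 | step 7 | trimethyl{[(4aR,7R,8aR)-5,5,8a-trimethyl-7-(trimethylsilyloxy)-3,4,4a,5,6,7,8,8a-octahydronaphthalen-2-yl]oxy}silane | C[Si](C)(C)OC1=C[C@]2(C)C[C@H](O[Si](C)(C)C)CC(C)(C)[C@H]2CC1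
F6 | step 14 | (2S,4aR,8S,8aR)-8-(3-hydroxybutyl)-4,4,8a-trimethyl-7-methylenedecahydronaphthalen-2-yl 3-methylbutanoate | C=C1CC[C@@H]2C(C)(C)C[C@H](OC(=O)CC(C)C)C[C@@]2(C)[C@H]1CCC(C)O
F7 | step 14 | (2S,4aR,8S,8aR)-4,4,8a-trimethyl-7-methylene-8-(3-oxobutyl)decahydronaphthalen-2-yl 3-methylbutanoate | C=C1CC[C@@H]2C(C)(C)C[C@H](OC(=O)CC(C)C)C[C@@]2(C)[C@H]1CCC(C)=O
F8 | step 14 | methyl (E)-3-methyl-5-[(1S,4aR,7S,8aR)-5,5,8a-trimethyl-2-methylene-7-(3-methylbutanoyloxy)decahydronaphthalen-1-yl]pent-2-enoate | C=C1CC[C@@H]2C(C)(C)C[C@H](OC(=O)CC(C)C)C[C@@]2(C)[C@H]1CC/C(C)=C/C(=O)OC
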